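## Retrosynthetic overview
1. The last step removes two silyl groups and exchanges Li+ for H+. Before that, the whole C3–OSO3 chain is attached to C5 in one C–C bond formation from an aryl boronate and 1,3-propanediol cyclic sulfate. The boronate comes from C–H borylation of the only unflanked aryl C–H.
2. Key disconnection: benzene ring B and the dihydrofuran ring are opened together to a 2-substituted furan carrying a tethered ethynyl ether (gold-catalysed furan–yne phenol synthesis). The ynol ether oxygen becomes ring O1. The furan oxygen becomes the C7 oxygen, which is then methylated.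
3. The ethynyl ether comes from a secondary benzylic alcohol and trichloroethylene, which supplies C7a and C7.
4. Both stereocentres come from one Evans syn aldol of an N-(2-furylacetyl)oxazolidinone with vanillin acetate. The syn aldol pair maps onto the trans-(2S,3R) ring pair.
5. Ring order: ring A is bought, and the furan is bought and consumed. Ring B and the O-heterocycle form together in step 6, and no ring forms afterwards.

Assumption: the target is wanted as the free hydrogen sulfate as drawn; it is released from its lithium salt only in the last operation and is kept cold.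

## Route

Step 1
Reactants: 1 2-(furan-2-yl)acetic acid; 2 (S)-4-benzyl-1,3-oxazolidin-2-one
Product: 4 (S)-4-benzyl-3-[2-(furan-2-yl)acetyl]-1,3-oxazolidin-2-one, via mixed pivalic anhydride 3 (not isolated)
Conditions: PivCl, Et3N, THF, −20 °C; then LiCl, 2, −20 °C → rt
Reagents that add atoms: pivaloyl chloride, CC(C)(C)C(=O)Cl (its atoms stay only in 3)
Why: Mixed-anhydride N-acylation of the Evans auxiliary: the LiCl-activated oxazolidinone attacks the less hindered furylacetyl carbonyl of 3, and no stereocentre is formed.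

Step 2
Reactants: 4 (S)-4-benzyl-3-[2-(furan-2-yl)acetyl]-1,3-oxazolidin-2-one; 5 vanillin acetate (4-formyl-2-methoxyphenyl acetate)
Product: 8 (S)-4-benzyl-3-[(2R,3S)-3-(4-acetoxy-3-methoxyphenyl)-2-(furan-2-yl)-3-hydroxypropanoyl]-1,3-oxazolidin-2-one, via (Z)-dibutylboron enolate 6 (not isolated), via dibutylboron aldolate 7 (not isolated)
Conditions: Bu2BOTf (1.15 equiv), Et3N (1.3 equiv), CH2Cl2, −78 → 0 °C; 5, −78 → 0 °C; pH 7 buffer, MeOH, 30% H2O2, 0 °C
Reagents that add atoms: dibutylboron triflate, CCCCB(CCCC)OS(=O)(=O)C(F)(F)F (its atoms stay only in 6 and 7)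
Why: Evans boron syn aldol: the (Z)-enolate reacts through a Zimmerman–Traxler chair on the face left open by the benzyl group of the (S)-auxiliary, which sets both stereocentres as the (2R,3S) syn pair that later becomes the trans-(2S,3R) ring pair.

Step 3
Reactants: 8 the syn aldol imide
Product: 9 (1S,2R)-2-(furan-2-yl)-1-(4-hydroxy-3-methoxyphenyl)propane-1,3-diol
Conditions: LiBH4 (4 equiv), H2O (1 equiv), Et2O/THF, 0 °C → rt; aqueous work-up
Reagents that add atoms: none
Why: Reductive cleavage of the N-acyl oxazolidinone with LiBH4 gives the primary alcohol and returns the auxiliary, the same hydride reduces off the aryl acetate, and neither stereocentre is touched.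

Step 4
Reactants: 9 the triol
Product: 10 (1S,2R)-2-(furan-2-yl)-1-[3-methoxy-4-(triisopropylsilyloxy)phenyl]-3-(triisopropylsilyloxy)propan-1-ol
Conditions: TIPSCl (2.2 equiv), imidazole (5 equiv), DMF, 0 °C → rt
Reagents that add atoms: triisopropylsilyl chloride, CC(C)[Si](Cl)(C(C)C)C(C)C
Why: Chemoselective silylation: the bulky chlorosilane takes the phenol and the primary alcohol and leaves the hindered secondary benzylic alcohol free, so one step protects both positions.

Step 5
Reactants: 10 the bis-silyl alcohol; 11 trichloroethylene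
Product: 15 triisopropyl{4-[(1S,2R)-1-(ethynyloxy)-2-(furan-2-yl)-3-(triisopropylsilyloxy)propyl]-2-methoxyphenoxy}silane, via (E)-1,2-dichlorovinyl ether 12 (not isolated), via chloroethynyl ether 13 (not isolated), via lithium alkoxyacetylide 14 (not isolated)
Conditions: KH, THF, 0 °C; 11 (1.2 equiv), −50 °C → rt; then n-BuLi (3 equiv), −78 → −40 °C; H2O quench at −78 °C; quick filtration over Et3N-deactivated silica, keep below 20 °C
Reagents that add atoms: trichloroethylene 11, ClC=C(Cl)Cl; n-butyllithium, [Li]CCCC (lithium stays only in 14)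
Why: Greene ynol ether synthesis: the potassium alkoxide adds to dichloroacetylene generated in situ, n-BuLi then eliminates HCl and exchanges the remaining chlorine, and protonation gives the terminal ynol ether with the C–O bond of the stereocentre intact.

Step 6 (key step)
Reactants: 15 the furan-tethered ethynyl ether
Product: 18 (2S,3R)-7-methoxy-2-[3-methoxy-4-(triisopropylsilyloxy)phenyl]-3-[(triisopropylsilyloxy)methyl]-2,3-dihydro-1-benzofuran, via fused oxepine 16 (not isolated), via 7-hydroxydihydrobenzofuran 17 (not isolated)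
Conditions: Ph3PAuNTf2 (3 mol %), 4 Å MS, CH2Cl2 (0.02 M), −20 °C → rt, 30 min; then evaporate, acetone, K2CO3, MeI, rt
Reagents that add atoms: iodomethane, CI
Why: Hashmi furan–yne phenol synthesis followed by Williamson methylation: monovalent gold polarises the ynol ether so that its O-bearing carbon is attacked 5-exo by the furan C2=C3 bond, the cyclopropyl gold carbenoid opens the furan, the freed carbonyl oxygen closes onto the carbenoid carbon to give oxepine 16 (arene oxide tautomer), and this opens toward the O1-stabilised cation to give phenol 17, so the dihydrofuran ring and benzene ring B form in one operation while no bond at C2 or C3 changes and the syn pair becomes trans-(2S,3R).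

Step 7
Reactants: 18 the 7-methoxydihydrobenzofuran
Product: 19 (2S,3R)-7-methoxy-2-[3-methoxy-4-(triisopropylsilyloxy)phenyl]-5-(4,4,5,5-tetramethyl-1,3,2-dioxaborolan-2-yl)-3-[(triisopropylsilyloxy)methyl]-2,3-dihydro-1-benzofuran
Conditions: [Ir(OMe)(cod)]2 (2 mol %), dtbpy (4 mol %), B2pin2 (1.0 equiv), THF, 65 °C
Reagents that add atoms: bis(pinacolato)diboron, CC1(C)OB(OC1(C)C)B1OC(C)(C)C(C)(C)O1
Why: Hartwig–Miyaura C–H borylation is sterically governed, and C5–H is the only aromatic C–H in 18 without an ortho substituent (all-alkyl silyl groups offer no competing arene), so boron enters at C5 only.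

Step 8
Reactants: 19 the aryl boronate; 20 1,3,2-dioxathiane 2,2-dioxide (1,3-propanediol cyclic sulfate)
Product: 21 lithium 3-{(2S,3R)-7-methoxy-2-[3-methoxy-4-(triisopropylsilyloxy)phenyl]-3-[(triisopropylsilyloxy)methyl]-2,3-dihydro-1-benzofuran-5-yl}propyl sulfate
Conditions: LiOtBu (1.1 equiv), DMF, rt, 15 min; then CuI (10 mol %), 20 (1.5 equiv, slow addition), 40 °C
Reagents that add atoms: 1,3,2-dioxathiane 2,2-dioxide 20, O=S1(=O)OCCCO1; lithium tert-butoxide (lithium counter-ion), [Li+].CC(C)(C)[O-]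
Why: Proposed new method: tert-butoxide turns 19 into a borate that passes its aryl group to monovalent copper, the aryl copper species opens a primary C–O bond of 20 by SN2-type oxidative addition and reductive elimination, and the leaving group stays in the product as a sulfate monoester anion that is too poor a leaving group to react again; the closest known reaction types are the CuI/LiOtBu alkylation of aryl boronic esters with primary alkyl halides and tosylates and the copper-catalysed opening of cyclic sulfates by Grignard reagents, and no stereocentre is involved.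

Step 9
Reactants: 21 the bis-silylated lithium sulfate
Product: 23 3-[(2S,3R)-2-(4-hydroxy-3-methoxyphenyl)-3-(hydroxymethyl)-7-methoxy-2,3-dihydro-1-benzofuran-5-yl]propyl hydrogen sulfate (target CNP0220090.1), via desilylated lithium sulfate 22 (not isolated)
Conditions: HF·pyridine, pyridine, THF, 0 °C → rt; evaporate; sulfonic acid cation-exchange resin (H+ form), H2O/MeCN, 0 °C; freeze-dry
Reagents that add atoms: none
Why: Fluoride-driven desilylation under buffered, nearly neutral conditions frees the phenol and the primary alcohol without touching the sulfate monoester or the benzylic ether, and cold cation exchange replaces Li+ by H+ with both stereocentres untouched.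

## Compound list
1 | 2-(furan-2-yl)acetic acid | OC(=O)Cc1ccco1 | starting material
2 | (S)-4-benzyl-1,3-oxazolidin-2-one | O=C1OC[C@H](Cc2ccccc2)N1 | starting material
3 | 2-(furan-2-yl)acetic pivalic anhydride (not isolated) | CC(C)(C)C(=O)OC(=O)Cc1ccco1 | intermediate
4 | (S)-4-benzyl-3-[2-(furan-2-yl)acetyl]-1,3-oxazolidin-2-one | O=C1OC[C@H](Cc2ccccc2)N1C(=O)Cc1ccco1 | intermediate
5 | vanillin acetate | COc1cc(C=O)ccc1OC(C)=O | starting material
6 | (Z)-dibutylboron enolate of 4 (not isolated) | O=C1OC[C@H](Cc2ccccc2)N1/C(OB(CCCC)CCCC)=C/c1ccco1 | intermediate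
7 | dibutylboron aldolate of 8 (not isolated) | O=C1OC[C@H](Cc2ccccc2)N1C(=O)[C@@H](c1ccco1)[C@H](OB(CCCC)CCCC)c1ccc(OC(C)=O)c(OC)c1 | intermediate
8 | (2R,3S) syn aldol imide | O=C1OC[C@H](Cc2ccccc2)N1C(=O)[C@@H](c1ccco1)[C@H](O)c1ccc(OC(C)=O)c(OC)c1 | intermediate
9 | (1S,2R)-2-(furan-2-yl)-1-(4-hydroxy-3-methoxyphenyl)propane-1,3-diol | OC[C@@H](c1ccco1)[C@H](O)c1ccc(O)c(OC)c1 | intermediate
10 | (1S,2R) bis-TIPS ether with free secondary alcohol | CC(C)[Si](C(C)C)(C(C)C)OC[C@@H](c1ccco1)[C@H](O)c1ccc(O[Si](C(C)C)(C(C)C)C(C)C)c(OC)c1 | intermediate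
11 | trichloroethylene | ClC=C(Cl)Cl | starting material
12 | (E)-1,2-dichlorovinyl ether of 10 (not isolated) | CC(C)[Si](C(C)C)(C(C)C)OC[C@@H](c1ccco1)[C@H](O/C(Cl)=C\Cl)c1ccc(O[Si](C(C)C)(C(C)C)C(C)C)c(OC)c1 | intermediate
13 | chloroethynyl ether of 10 (not isolated) | CC(C)[Si](C(C)C)(C(C)C)OC[C@@H](c1ccco1)[C@H](OC#CCl)c1ccc(O[Si](C(C)C)(C(C)C)C(C)C)c(OC)c1 | intermediate
14 | lithium alkoxyacetylide of 10 (not isolated) | CC(C)[Si](C(C)C)(C(C)C)OC[C@@H](c1ccco1)[C@H](OC#C[Li])c1ccc(O[Si](C(C)C)(C(C)C)C(C)C)c(OC)c1 | intermediate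
15 | (1S,2R) ethynyl ether of 10 | CC(C)[Si](C(C)C)(C(C)C)OC[C@@H](c1ccco1)[C@H](OC#C)c1ccc(O[Si](C(C)C)(C(C)C)C(C)C)c(OC)c1 | intermediate
16 | (2S,3R) dihydrofuran-fused oxepine, valence tautomer of the 6,7-arene oxide (not isolated) | COc1cc([C@H]2OC3=COC=CC=C3[C@@H]2CO[Si](C(C)C)(C(C)C)C(C)C)ccc1O[Si](C(C)C)(C(C)C)C(C)C | intermediate
17 | (2S,3R) 2,3-dihydro-1-benzofuran-7-ol, bis-TIPS (not isolated) | COc1cc([C@H]2Oc3c(O)cccc3[C@@H]2CO[Si](C(C)C)(C(C)C)C(C)C)ccc1O[Si](C(C)C)(C(C)C)C(C)C | intermediate
18 | (2S,3R) 7-methoxy-2,3-dihydro-1-benzofuran, bis-TIPS | COc1cc([C@H]2Oc3c(OC)cccc3[C@@H]2CO[Si](C(C)C)(C(C)C)C(C)C)ccc1O[Si](C(C)C)(C(C)C)C(C)C | intermediate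
19 | 5-Bpin derivative of 18 | COc1cc([C@H]2Oc3c(OC)cc(B4OC(C)(C)C(C)(C)O4)cc3[C@@H]2CO[Si](C(C)C)(C(C)C)C(C)C)ccc1O[Si](C(C)C)(C(C)C)C(C)C | intermediate
20 | 1,3,2-dioxathiane 2,2-dioxide | O=S1(=O)OCCCO1 | starting material
21 | bis-TIPS lithium propyl sulfate | COc1cc([C@H]2Oc3c(OC)cc(CCCOS(=O)(=O)[O-])cc3[C@@H]2CO[Si](C(C)C)(C(C)C)C(C)C)ccc1O[Si](C(C)C)(C(C)C)C(C)C.[Li+] | intermediate
22 | lithium salt of the target (not isolated) | COc1cc([C@H]2Oc3c(OC)cc(CCCOS(=O)(=O)[O-])cc3[C@@H]2CO)ccc1O.[Li+] | intermediate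
23 | CNP0220090.1, (2S,3R) | COc1cc([C@H]2Oc3c(OC)cc(CCCOS(=O)(=O)O)cc3[C@@H]2CO)ccc1O | target

## Step count and risks
Total steps: 9. Longest linear sequence: 9 (from 1). All other carbon inputs (2, 5, 11, 20) are bought.

**Step 6, gold cycloisomerisation.**
- The activated ynol ether sits on an electron-rich benzylic carbon. It could therefore ionise, undergo a [3,3] shift or hydroarylation into ring A, or be hydrated to the acetate.
- The fallback buys ring B instead of making it. It sets out from 2 and 5 and replaces 1 by (2-bromo-3-methoxyphenyl)acetic acid.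
- The acid goes through its mixed pivalic anhydride F3 to the imide F4. The (Z)-dibutylboron enolate F5 of this imide adds to 5 to give the boron aldolate F6. Oxidative work-up then gives the (2S,3S) syn aldol F7, which has the same spatial arrangement as 8.
- LiBH4 gives the triol F8, and TIPSCl gives the bis-silyl alcohol F9.
- An intramolecular Ullmann-type C–O coupling of the secondary alcohol onto the aryl bromide (CuI, 1,10-phenanthroline, Cs2CO3, toluene, 110 °C) closes the dihydrofuran with both stereocentres retained. The fallback comes back to the route at 18.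

**Step 5, ynol ether formation.**
- The potassium alkoxide could trigger silyl migration from the primary oxygen.
- The secondary benzylic ynol ether can decompose by retro-ene loss of ketene.
- The fallback avoids the alkoxide and builds the two carbons from a formate. It sets out from 10.
- Formic acetic anhydride and pyridine give the formate ester F1. Dichloromethylenation of the formate carbonyl (PPh3, CCl4, THF, reflux) gives the 2,2-dichlorovinyl ether F2.
- n-BuLi (2.2 equiv, −78 °C) takes F2 through the same chloroalkyne 13 and acetylide 14. A water quench brings it back to the route at 15.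

**Step 8, copper-catalysed opening of the cyclic sulfate.**
- Free tert-butoxide may consume 20.
- The boronate may protodeboronate.
- Loss of the phenolic silyl group would lead to O-alkylation.
- The fallback introduces the sulfate by O-sulfation instead of C–C bond formation. It sets out from 19.
- Suzuki–Miyaura allylation (Pd(PPh3)4, allyl bromide, K2CO3, THF/H2O) gives the 5-allyl compound F10. 9-BBN adds to the terminal alkene to give the B-alkyl borane F11.
- NaBO3·4H2O oxidises this to the primary alcohol F12, which carries the only free OH in the molecule.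
- SO3·pyridine gives the pyridinium sulfate F13, and treatment with LiOH brings it back to the route at 21.

## Further compounds
F1 | step 5 | formate ester of 10 | CC(C)[Si](C(C)C)(C(C)C)OC[C@@H](c1ccco1)[C@H](OC=O)c1ccc(O[Si](C(C)C)(C(C)C)C(C)C)c(OC)c1
F2 | step 5 | 2,2-dichlorovinyl ether of 10 | CC(C)[Si](C(C)C)(C(C)C)OC[C@@H](c1ccco1)[C@H](OC=C(Cl)Cl)c1ccc(O[Si](C(C)C)(C(C)C)C(C)C)c(OC)c1
F3 | step 6 | (2-bromo-3-methoxyphenyl)acetic pivalic anhydride | CC(C)(C)C(=O)OC(=O)Cc1cccc(OC)c1Br
F4 | step 6 | (S)-4-benzyl-3-[2-(2-bromo-3-methoxyphenyl)acetyl]-1,3-oxazolidin-2-one | O=C1OC[C@H](Cc2ccccc2)N1C(=O)Cc1cccc(OC)c1Br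
F5 | step 6 | (Z)-dibutylboron enolate of F4 | O=C1OC[C@H](Cc2ccccc2)N1/C(OB(CCCC)CCCC)=C/c1cccc(OC)c1Br
F6 | step 6 | dibutylboron aldolate of F7 | O=C1OC[C@H](Cc2ccccc2)N1C(=O)[C@@H](c1cccc(OC)c1Br)[C@H](OB(CCCC)CCCC)c1ccc(OC(C)=O)c(OC)c1
F7 | step 6 | (2S,3S) syn aldol imide of the bromoaryl series | O=C1OC[C@H](Cc2ccccc2)N1C(=O)[C@@H](c1cccc(OC)c1Br)[C@H](O)c1ccc(OC(C)=O)c(OC)c1
F8 | step 6 | (1S,2R)-2-(2-bromo-3-methoxyphenyl)-1-(4-hydroxy-3-methoxyphenyl)propane-1,3-diol | OC[C@@H](c1cccc(OC)c1Br)[C@H](O)c1ccc(O)c(OC)c1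
F9 | step 6 | bis-TIPS ether of F8 with free secondary alcohol | CC(C)[Si](C(C)C)(C(C)C)OC[C@@H](c1cccc(OC)c1Br)[C@H](O)c1ccc(O[Si](C(C)C)(C(C)C)C(C)C)c(OC)c1
F10 | step 8 | 5-allyl derivative of 18 | COc1cc([C@H]2Oc3c(OC)cc(CC=C)cc3[C@@H]2CO[Si](C(C)C)(C(C)C)C(C)C)ccc1O[Si](C(C)C)(C(C)C)C(C)C
F11 | step 8 | 9-BBN adduct of F10 | COc1cc([C@H]2Oc3c(OC)cc(CCCB4C5CCCC4CCC5)cc3[C@@H]2CO[Si](C(C)C)(C(C)C)C(C)C)ccc1O[Si](C(C)C)(C(C)C)C(C)C
F12 | step 8 | 5-(3-hydroxypropyl) derivative of 18 | COc1cc([C@H]2Oc3c(OC)cc(CCCO)cc3[C@@H]2CO[Si](C(C)C)(C(C)C)C(C)C)ccc1O[Si](C(C)C)(C(C)C)C(C)C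
F13 | step 8 | pyridinium salt of the bis-TIPS propyl sulfate | COc1cc([C@H]2Oc3c(OC)cc(CCCOS(=O)(=O)[O-])cc3[C@@H]2CO[Si](C(C)C)(C(C)C)C(C)C)ccc1O[Si](C(C)C)(C(C)C)C(C)C.c1cc[nH+]cc1
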